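**Strategy.** The six-membered carbocycle of the tetralin (C1, C2, C3, C4, C4a, C8a) is disconnected at C1–C8a by a dienone–phenol rearrangement. In ring B the C7 oxygen lies para to C4a, so a C7-keto spiro[4.5]decadienone with C4a as spiro atom is available by para-alkylation of a phenoxide. Acid then moves the p-alkoxybenzylic carbon C1 from C4a to the adjacent C8a: in one operation the cyclopentane becomes the cyclohexane ring, the arene is restored and the aryl group settles trans to C2. The precursor is an all-trans 1-aryl-2,3-bis(silyloxymethyl)-7-benzyloxyspiro[4.5]deca-6,9-dien-8-one made from an (R)-β-benzyl-γ-butyrolactone; the liberated C7 phenol is methylated afterwards.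

Key step: step 9

Remark: locants C1–C8a are those of the tetralin core of the target (aryl on C1, CH2OH on C2 and C3, OH on C6, OMe on C7) and denote the same atoms in every precursor. Compound 1 is taken as a catalogue chemical. The carbinol carbon (later C1) is carried as an epimer mixture from step 5 to step 8, because step 9 fixes it.

Step 1
Reactants: 1 3-(benzyloxy)-4-hydroxybenzaldehyde
Product: 2 3-(benzyloxy)-4-(methoxymethoxy)benzaldehyde
Conditions: MOMCl, iPr2NEt, CH2Cl2, 0 °C to rt
Reagents that add atoms: chloromethyl methyl ether, COCCl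
Why: O-alkylation of the phenol (MOM protection) masks the future C7 oxygen as a base-stable acetal that survives the Stobbe and hydride steps and can be removed by acid before any acid-sensitive benzylic alcohol is present.

Step 2
Reactants: 2 3-(benzyloxy)-4-(methoxymethoxy)benzaldehyde; 3 dimethyl succinate
Product: 4 (3E)-4-[3-(benzyloxy)-4-(methoxymethoxy)phenyl]-3-(methoxycarbonyl)but-3-enoic acid
Conditions: NaOMe, MeOH, reflux; then cold 1 M HCl to pH 3
Reagents that add atoms: none
Why: Stobbe condensation (aldol addition, lactonisation onto the distal ester, base-induced ring opening) should give the (E)-arylidene half-ester that carries C4, C3, C2 and both future hydroxymethyl carbons.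

Step 3
Reactants: 4 (3E)-4-[3-(benzyloxy)-4-(methoxymethoxy)phenyl]-3-(methoxycarbonyl)but-3-enoic acid
Product: 5 (3R)-4-[3-(benzyloxy)-4-(methoxymethoxy)phenyl]-3-(methoxycarbonyl)butanoic acid
Conditions: H2 (5 bar), [Rh(cod)((S,S)-Et-DuPhos)]BF4 (0.5 mol %), NaOMe (10 mol %), MeOH, rt
Reagents that add atoms: none
Why: Rhodium–bisphospholane asymmetric hydrogenation of a Stobbe-derived itaconate half-ester reduces one enantioface of the chelated substrate and sets C3 as R (the ligand antipode is chosen for this sense); aryl benzyl ethers are inert to the homogeneous catalyst.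

Step 4
Reactants: 5 (3R)-4-[3-(benzyloxy)-4-(methoxymethoxy)phenyl]-3-(methoxycarbonyl)butanoic acid
Product: 7 (4R)-4-{[3-(benzyloxy)-4-hydroxyphenyl]methyl}oxolan-2-one, via hydroxy acid 6 (not isolated)
Conditions: LiOH (1.0 equiv), THF–MeOH; LiBH4, THF, 0 °C to rt; then 3 M aq HCl, THF, 50 °C
Reagents that add atoms: none
Why: Chemoselective borohydride reduction of the ester beside the carboxylate salt, then acid-promoted lactonisation with concurrent hydrolysis of the MOM acetal, should give the β-benzyl-γ-butyrolactone with C3 untouched.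

Step 5
Reactants: 7 (4R)-4-{[3-(benzyloxy)-4-hydroxyphenyl]methyl}oxolan-2-one; 8 4-(benzyloxy)-3-methoxybenzaldehyde
Product: 9 (3S,4R)-4-{[3-(benzyloxy)-4-hydroxyphenyl]methyl}-3-{[4-(benzyloxy)-3-methoxyphenyl](hydroxy)methyl}oxolan-2-one (both carbinol epimers)
Conditions: LiN(SiMe3)2 (2.2 equiv), THF, −78 °C; then 8, −78 °C; sat. NH4Cl at −78 °C
Reagents that add atoms: none
Why: Aldol addition of the lactone enolate (phenol carried as lithium phenoxide) to the aldehyde anti to the C3 benzyl group sets C2 trans to C3; the carbinol configuration is left open because it is erased later.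

Step 6
Reactants: 9 (3S,4R)-4-{[3-(benzyloxy)-4-hydroxyphenyl]methyl}-3-{[4-(benzyloxy)-3-methoxyphenyl](hydroxy)methyl}oxolan-2-one
Product: 10 (2R,3R)-2-{[3-(benzyloxy)-4-hydroxyphenyl]methyl}-3-{[4-(benzyloxy)-3-methoxyphenyl](hydroxy)methyl}butane-1,4-diol (both carbinol epimers)
Conditions: LiAlH4, THF, −10 to 0 °C; H2O, 15% aq NaOH, H2O work-up
Reagents that add atoms: none
Why: Hydride reduction of the lactone to the 1,4-diol opens the ring, so that the later cyclopentane is not trans-fused to a lactone; no stereocentre is touched.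

Step 7
Reactants: 10 (2R,3R)-2-{[3-(benzyloxy)-4-hydroxyphenyl]methyl}-3-{[4-(benzyloxy)-3-methoxyphenyl](hydroxy)methyl}butane-1,4-diol
Product: 11 (2R,3R)-1-[4-(benzyloxy)-3-methoxyphenyl]-3-{[3-(benzyloxy)-4-{[tert-butyl(dimethyl)silyl]oxy}phenyl]methyl}-4-{[tert-butyl(dimethyl)silyl]oxy}-2-({[tert-butyl(dimethyl)silyl]oxy}methyl)butan-1-ol (both C1 epimers)
Conditions: TBSCl (3.3 equiv), imidazole, DMF, 0 °C
Reagents that add atoms: tert-butyldimethylsilyl chloride, CC(C)(C)[Si](C)(C)Cl
Why: Chemoselective silylation: the phenol and the two primary hydroxyls react much faster than the hindered secondary benzylic hydroxyl, and the aryl silyl ether serves as the latent phenoxide.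

Step 8
Reactants: 11 tris-silyl benzylic alcohol (name as above)
Product: 13 (1S,2R,3R)-7-(benzyloxy)-1-[4-(benzyloxy)-3-methoxyphenyl]-2,3-bis({[tert-butyl(dimethyl)silyl]oxy}methyl)spiro[4.5]deca-6,9-dien-8-one (both configurations at the spiro carbon), via benzylic chloride 12 (not isolated)
Conditions: MsCl, Et3N, CH2Cl2, −40 to −10 °C; then CsF, DMF (0.01 M), 0 °C to rt
Reagents that add atoms: none
Why: The p-alkoxybenzylic mesylate collapses to the chloride, and fluoride then unmasks the C7 phenoxide, whose para carbon C4a alkylates C1 to close the five-membered ring (alkylative dearomatisation of a para-substituted phenoxide, Winstein Ar1-5 participation); the aryl group is expected trans to the C2 substituent.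

Step 9
Reactants: 13 spirodienone (name as above)
Product: 15 [(1S,2R,3R)-6-(benzyloxy)-1-[4-(benzyloxy)-3-methoxyphenyl]-7-hydroxy-1,2,3,4-tetrahydronaphthalene-2,3-diyl]dimethanol, via bis-silyl tetralin phenol 14 (not isolated)
Conditions: CF3CO2H–CH2Cl2 (1:4), −20 to 0 °C; then CF3CO2H–THF–H2O, rt; K2CO3, MeOH work-up
Reagents that add atoms: none
Why: O-Protonation of the cross-conjugated dienone gives a 4-hydroxyarenium ion in which benzylic C1, supported by the 4-benzyloxy-3-methoxyphenyl group, shifts from C4a to the neighbouring C8a, and loss of the C8a proton restores the arene. The closest known reaction is the acid-catalysed dienone–phenol rearrangement of 4,4-disubstituted cyclohexa-2,5-dienones, including spiro[4.5]deca-6,9-dien-8-ones that give tetrahydronaphthols. No ring is closed from a chain: the six-membered ring C1–C2–C3–C4–C4a–C8a arises by 1,2-shift enlargement of the cyclopentane C1–C2–C3–C4–C4a. C2 and C3 are spectators; C1 migrates suprafacially with retention, and if the shift instead passes through the free benzylic cation, re-closure at C8a places the aryl group pseudo-equatorial and trans to the C2 substituent, so both courses converge on the 1,2-trans-2,3-trans isomer. The step needs C1 rather than primary C4 to migrate and C8a rather than C5 to receive it: the first follows from the cation-stabilising aryl group on C1, the second from C5 being the electron-rich, hindered β-carbon of the C5=C6–OBn enol ether, while bonding at C8a gives an arenium ion stabilised by the para benzyloxy group. Aqueous acid in the same flask then removes the two primary silyl ethers.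

Step 10
Reactants: 15 tetralin phenol diol (name as above)
Product: 16 [(1S,2R,3R)-6-(benzyloxy)-1-[4-(benzyloxy)-3-methoxyphenyl]-7-methoxy-1,2,3,4-tetrahydronaphthalene-2,3-diyl]dimethanol
Conditions: MeI, K2CO3, acetone, 40 °C
Reagents that add atoms: iodomethane, CI
Why: Williamson methylation of the only free phenol (C7–OH); carbonate does not deprotonate the aliphatic hydroxyls.

Step 11
Reactants: 16 methyl ether (name as above)
Product: 17 (1S,2R,3R)-1-(4-hydroxy-3-methoxyphenyl)-2,3-bis(hydroxymethyl)-7-methoxy-1,2,3,4-tetrahydronaphthalen-6-ol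
Conditions: H2 (1 atm), Pd/C (10 wt %), EtOAc–MeOH, rt
Reagents that add atoms: none
Why: Hydrogenolysis of the two aryl benzyl ethers under neutral conditions leaves the diarylmethine C1–H bond and the primary alcohols intact.

**Compound list**

1 | 3-(benzyloxy)-4-hydroxybenzaldehyde | O=Cc1ccc(O)c(OCc2ccccc2)c1 | starting material
2 | 3-(benzyloxy)-4-(methoxymethoxy)benzaldehyde | COCOc1ccc(C=O)cc1OCc1ccccc1 | intermediate
3 | dimethyl succinate | COC(=O)CCC(=O)OC | starting material
4 | (3E)-4-[3-(benzyloxy)-4-(methoxymethoxy)phenyl]-3-(methoxycarbonyl)but-3-enoic acid | COC(=O)/C(CC(=O)O)=C/c1ccc(OCOC)c(OCc2ccccc2)c1 | intermediate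
5 | (3R)-4-[3-(benzyloxy)-4-(methoxymethoxy)phenyl]-3-(methoxycarbonyl)butanoic acid | COCOc1ccc(C[C@@H](C(=O)OC)CC(=O)O)cc1OCc1ccccc1 | intermediate
6 | (3R)-4-[3-(benzyloxy)-4-(methoxymethoxy)phenyl]-3-(hydroxymethyl)butanoic acid (formed as its lithium salt) | COCOc1ccc(C[C@@H](CO)CC(=O)O)cc1OCc1ccccc1 | intermediate (not isolated)
7 | (4R)-4-{[3-(benzyloxy)-4-hydroxyphenyl]methyl}oxolan-2-one | Oc1ccc(C[C@H]2COC(=O)C2)cc1OCc1ccccc1 | intermediate
8 | 4-(benzyloxy)-3-methoxybenzaldehyde | COc1cc(C=O)ccc1OCc1ccccc1 | starting material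
9 | (3S,4R)-4-{[3-(benzyloxy)-4-hydroxyphenyl]methyl}-3-{[4-(benzyloxy)-3-methoxyphenyl](hydroxy)methyl}oxolan-2-one, carbinol epimers | Oc1ccc(C[C@H]2COC(=O)[C@@H]2C(O)c2ccc(OCc3ccccc3)c(OC)c2)cc1OCc1ccccc1 | intermediate
10 | (2R,3R)-2-{[3-(benzyloxy)-4-hydroxyphenyl]methyl}-3-{[4-(benzyloxy)-3-methoxyphenyl](hydroxy)methyl}butane-1,4-diol, carbinol epimers | Oc1ccc(C[C@@H](CO)[C@@H](C(O)c2ccc(OCc3ccccc3)c(OC)c2)CO)cc1OCc1ccccc1 | intermediate
11 | tris-TBS ether of 10 (phenol and both primary hydroxyls silylated, benzylic hydroxyl free), (2R,3R), C1 epimers | CC(C)(C)[Si](C)(C)Oc1ccc(C[C@@H](CO[Si](C)(C)C(C)(C)C)[C@@H](C(O)c2ccc(OCc3ccccc3)c(OC)c2)CO[Si](C)(C)C(C)(C)C)cc1OCc1ccccc1 | intermediate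
12 | benzylic chloride corresponding to 11 (Cl in place of the benzylic OH), C1 epimers | CC(C)(C)[Si](C)(C)Oc1ccc(C[C@@H](CO[Si](C)(C)C(C)(C)C)[C@@H](C(Cl)c2ccc(OCc3ccccc3)c(OC)c2)CO[Si](C)(C)C(C)(C)C)cc1OCc1ccccc1 | intermediate (not isolated)
13 | (1S,2R,3R)-7-(benzyloxy)-1-[4-(benzyloxy)-3-methoxyphenyl]-2,3-bis({[tert-butyl(dimethyl)silyl]oxy}methyl)spiro[4.5]deca-6,9-dien-8-one, both spiro epimers | O=C1C=CC2(C=C1OCc1ccccc1)C[C@@H](CO[Si](C)(C)C(C)(C)C)[C@H](CO[Si](C)(C)C(C)(C)C)[C@H]2c1ccc(OCc2ccccc2)c(OC)c1 | intermediate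
14 | (1S,2R,3R)-6-(benzyloxy)-1-[4-(benzyloxy)-3-methoxyphenyl]-2,3-bis({[tert-butyl(dimethyl)silyl]oxy}methyl)-1,2,3,4-tetrahydronaphthalen-7-ol | COc1cc([C@H]2c3cc(O)c(OCc4ccccc4)cc3C[C@@H](CO[Si](C)(C)C(C)(C)C)[C@@H]2CO[Si](C)(C)C(C)(C)C)ccc1OCc1ccccc1 | intermediate (not isolated)
15 | [(1S,2R,3R)-6-(benzyloxy)-1-[4-(benzyloxy)-3-methoxyphenyl]-7-hydroxy-1,2,3,4-tetrahydronaphthalene-2,3-diyl]dimethanol | COc1cc([C@H]2c3cc(O)c(OCc4ccccc4)cc3C[C@@H](CO)[C@@H]2CO)ccc1OCc1ccccc1 | intermediate
16 | [(1S,2R,3R)-6-(benzyloxy)-1-[4-(benzyloxy)-3-methoxyphenyl]-7-methoxy-1,2,3,4-tetrahydronaphthalene-2,3-diyl]dimethanol | COc1cc([C@H]2c3cc(OC)c(OCc4ccccc4)cc3C[C@@H](CO)[C@@H]2CO)ccc1OCc1ccccc1 | intermediate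
17 | (1S,2R,3R)-1-(4-hydroxy-3-methoxyphenyl)-2,3-bis(hydroxymethyl)-7-methoxy-1,2,3,4-tetrahydronaphthalen-6-ol | COc1cc([C@H]2c3cc(OC)c(O)cc3C[C@@H](CO)[C@@H]2CO)ccc1O | target

**Step count.** Total: 11 steps. Longest linear sequence: 11 steps (1 to 17); compounds 3 and 8 enter as purchased materials.

**Steps most likely to fail**

Step 8 (spirocyclisation). The benzylic chloride may ionise and lose the C2 proton to a styrene, or be captured by the oxygen of the C3 silyloxymethyl group with desilylation to a tetrahydrofuran, before the phenoxide carbon reacts; intermolecular alkylation may intrude if dilution is insufficient. The fallback sets out from 11 and replaces the anionic alkylation by an acid-catalysed ipso-Friedel–Crafts alkylation of the free phenol. K2CO3 in MeOH at rt should cleave only the aryl silyl ether and give the free phenol with intact primary silyl ethers and free benzylic hydroxyl F1. Bi(OTf)3 (5 mol %) in MeCN at −20 °C should then ionise the benzylic alcohol and let the para carbon of the phenol capture C1 with loss of a proton from oxygen. This comes back to the route at 13; any material that closes directly at C8a is compound 14, which step 9 carries to 15 as well.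

Step 9 (key step). The shift may go in part to C5 instead of C8a, a free C1 cation may lose the C2 proton (styrene formation and scrambling of C2), or turnover may be slow because the 2-alkoxydienone is weakly basic. The fallback sets out from 13 and splits the rearrangement into solvolysis and ring closure under milder acids. Camphorsulfonic acid in MeOH at 40 °C should cleave the C4a–C1 bond with rearomatisation, trap C1 as its methyl ether and remove both silyl groups, giving the ring-opened benzylic methyl ether triol F2. BF3·OEt2 in CH2Cl2 at −40 °C should then effect the intramolecular Friedel–Crafts alkylation para to the benzyloxy group, the classical aryltetralin-lignan closure, with the aryl group trans to C2. This comes back to the route at 15.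

Step 5 (aldol). The phenoxide–enolate dianion may aggregate and enolise incompletely, and the aldolate may revert on quenching or warming. The fallback sets out from 7 and carries the phenol as a silyl ether so that a simple mono-enolate is used. TBSCl and imidazole in DMF should give the aryl silyl ether of the lactone F3. LiN(iPr)2 (1.1 equiv) in THF at −78 °C followed by aldehyde 8 should give the trans aldol adduct with silylated phenol F4. LiBH4 in THF at 0 °C should reduce the lactone while keeping the aryl silyl ether and give the triol with silylated phenol F5. TBSCl (2.2 equiv) and imidazole at 0 °C should then silylate the two primary hydroxyls. This comes back to the route at 11.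

**Further compounds**

F1 | step 8 | (2R,3R)-1-[4-(benzyloxy)-3-methoxyphenyl]-3-{[3-(benzyloxy)-4-hydroxyphenyl]methyl}-4-{[tert-butyl(dimethyl)silyl]oxy}-2-({[tert-butyl(dimethyl)silyl]oxy}methyl)butan-1-ol, C1 epimers | Oc1ccc(C[C@@H](CO[Si](C)(C)C(C)(C)C)[C@@H](C(O)c2ccc(OCc3ccccc3)c(OC)c2)CO[Si](C)(C)C(C)(C)C)cc1OCc1ccccc1
F2 | step 9 | (2R,3R)-2-{[3-(benzyloxy)-4-hydroxyphenyl]methyl}-3-{[4-(benzyloxy)-3-methoxyphenyl](methoxy)methyl}butane-1,4-diol, epimers at the methoxy-bearing carbon | Oc1ccc(C[C@@H](CO)[C@@H](C(OC)c2ccc(OCc3ccccc3)c(OC)c2)CO)cc1OCc1ccccc1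
F3 | step 5 | (4R)-4-{[3-(benzyloxy)-4-{[tert-butyl(dimethyl)silyl]oxy}phenyl]methyl}oxolan-2-one | CC(C)(C)[Si](C)(C)Oc1ccc(C[C@H]2COC(=O)C2)cc1OCc1ccccc1
F4 | step 5 | (3S,4R)-4-{[3-(benzyloxy)-4-{[tert-butyl(dimethyl)silyl]oxy}phenyl]methyl}-3-{[4-(benzyloxy)-3-methoxyphenyl](hydroxy)methyl}oxolan-2-one, carbinol epimers | CC(C)(C)[Si](C)(C)Oc1ccc(C[C@H]2COC(=O)[C@@H]2C(O)c2ccc(OCc3ccccc3)c(OC)c2)cc1OCc1ccccc1
F5 | step 5 | (2R,3R)-2-{[3-(benzyloxy)-4-{[tert-butyl(dimethyl)silyl]oxy}phenyl]methyl}-3-{[4-(benzyloxy)-3-methoxyphenyl](hydroxy)methyl}butane-1,4-diol, carbinol epimers | CC(C)(C)[Si](C)(C)Oc1ccc(C[C@@H](CO)[C@@H](C(O)c2ccc(OCc3ccccc3)c(OC)c2)CO)cc1OCc1ccccc1
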